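The route rests on cutting C5–C1' and on reading C3 of the 1,2-dioxolane ring as a hidden prochiral centre. C3 carries two arms at the CH2–C(=O) level, C4–C5 and CH2–CO2H. Both arms are folded into one achiral six-membered anhydride, 4-methyl-4-(silylperoxy)oxane-2,6-dione. Its rhodium-catalysed enantioselective alkylative opening by the complete C1'–C10' alkylzinc reagent joins the two halves, makes C3 stereogenic and frees the acetic acid arm in one operation. The keto acid is then closed to a bridged peroxyketal lactone. Its tethered carboxylate steers the last methyl group onto C5, trans to the acid arm.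

Key step: step 13

Remark: numbering is O1–O2–C3(CH2CO2H)–C4–C5 in the ring and C1'–C10' along the side chain; the sense of induction of t-Bu-PHOX on the anhydride has no precedent, so the S ligand is assumed to give 3R and its antipode is taken otherwise.

Step 1
Reactants: 1 1-phenylprop-2-en-1-ol (racemic)
Product: 3 (E)-5-phenylpent-4-enal, via allyl vinyl ether 2 (not isolated)
Conditions: n-BuOCH=CH2 (excess), Pd(OCOCF3)2 (1 mol %), 4,7-diphenyl-1,10-phenanthroline (1 mol %), Et3N (cat.), 75 °C; evaporate; toluene, 110 °C
Reagents that add atoms: n-butyl vinyl ether, C=COCCCC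
Why: Palladium-catalysed vinyl ether exchange and Claisen rearrangement through a chair with the phenyl group equatorial should give the E alkene, and conjugation with the arene drives the shift.

Step 2
Reactants: 3 (E)-5-phenylpent-4-enal
Product: 4 [(1E,5E)-6-iodohexa-1,5-dien-1-yl]benzene
Conditions: CrCl2 (6 equiv), CHI3 (2 equiv), dioxane/THF, 0 → 23 °C
Reagents that add atoms: iodoform, IC(I)I
Why: Takai olefination, in which the geminal dichromium reagent made from CHI3 adds to the aldehyde and eliminates from the less crowded adduct, should give the E vinyl iodide and leave the styrene untouched.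

Step 3
Reactants: 5 methyl (S)-3-hydroxy-2-methylpropanoate
Product: 6 methyl (S)-3-[(tert-butyldimethylsilyl)oxy]-2-methylpropanoate
Conditions: TBSCl, imidazole, CH2Cl2, 23 °C
Reagents that add atoms: tert-butyldimethylsilyl chloride, CC(C)(C)[Si](C)(C)Cl
Why: Standard silylation of a primary alcohol, which leaves the chiral pool stereocentre (the later C2') untouched.

Step 4
Reactants: 6 methyl (S)-3-[(tert-butyldimethylsilyl)oxy]-2-methylpropanoate
Product: 7 (S)-3-[(tert-butyldimethylsilyl)oxy]-2-methylpropanal
Conditions: i-Bu2AlH (1.05 equiv), CH2Cl2, −78 °C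
Reagents that add atoms: none
Why: Partial ester reduction stops at the tetrahedral aluminium hemiacetal at −78 °C, and the non-basic medium keeps the alpha stereocentre intact.

Step 5
Reactants: 7 (S)-3-[(tert-butyldimethylsilyl)oxy]-2-methylpropanal
Product: 8 (R)-tert-butyldimethyl[(2-methylbut-3-en-1-yl)oxy]silane
Conditions: Ph3PCH3Br, n-BuLi, THF, −78 → 0 °C
Reagents that add atoms: methyltriphenylphosphonium bromide, C[P+](c1ccccc1)(c1ccccc1)c1ccccc1.[Br-]
Why: Wittig methylenation with the non-stabilised ylide is fast at low temperature, so the alpha-chiral aldehyde should not epimerise (the descriptor changes only through the priority rules).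

Step 6
Reactants: 8 (R)-tert-butyldimethyl[(2-methylbut-3-en-1-yl)oxy]silane; 4 [(1E,5E)-6-iodohexa-1,5-dien-1-yl]benzene
Product: 10 tert-butyldimethyl{[(2R,5E,9E)-2-methyl-10-phenyldeca-5,9-dien-1-yl]oxy}silane, via B-alkyl-9-BBN adduct 9 (not isolated)
Conditions: 9-BBN-H, THF, 23 °C; then 4, PdCl2(dppf) (5 mol %), AsPh3 (5 mol %), Cs2CO3, DMF/H2O, 23 °C
Reagents that add atoms: none
Why: Anti-Markovnikov hydroboration of the terminal alkene followed by B-alkyl Suzuki–Miyaura coupling forms C4'–C5' with retention of the E geometry of the vinyl iodide and does not touch C2'.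

Step 7
Reactants: 10 tert-butyldimethyl{[(2R,5E,9E)-2-methyl-10-phenyldeca-5,9-dien-1-yl]oxy}silane
Product: 11 (2R,5E,9E)-2-methyl-10-phenyldeca-5,9-dien-1-ol
Conditions: Bu4NF, THF, 23 °C
Reagents that add atoms: none
Why: Fluoride-driven desilylation of a primary TBS ether.

Step 8
Reactants: 11 (2R,5E,9E)-2-methyl-10-phenyldeca-5,9-dien-1-ol
Product: 12 [(1E,5E,9R)-10-iodo-9-methyldeca-1,5-dien-1-yl]benzene
Conditions: I2, PPh3, imidazole, CH2Cl2, 0 °C
Reagents that add atoms: iodine, II
Why: Appel-type iodination by SN2 at the primary C1', one carbon away from the stereocentre.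

Step 9
Reactants: 13 4-methylhepta-1,6-dien-4-ol
Product: 14 4-hydroperoxy-4-methylhepta-1,6-diene
Conditions: 50% aq. H2O2 (excess), H2SO4 (cat.), 0 °C
Reagents that add atoms: hydrogen peroxide, OO
Why: Acid-catalysed perhydrolysis (SN1) of a tertiary alcohol, in which the large excess of H2O2 should trap the tertiary cation before elimination; the carbon is not yet stereogenic.

Step 10
Reactants: 14 4-hydroperoxy-4-methylhepta-1,6-diene
Product: 15 tert-butyldimethylsilyl 4-methylhepta-1,6-dien-4-yl peroxide
Conditions: TBSCl, imidazole, DMF, 0 °C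
Reagents that add atoms: tert-butyldimethylsilyl chloride, CC(C)(C)[Si](C)(C)Cl
Why: Silylation of the hydroperoxide masks the acidic O–H and gives a hindered silyl alkyl peroxide that should tolerate oxidants, carbodiimide and organozinc reagents.

Step 11
Reactants: 15 tert-butyldimethylsilyl 4-methylhepta-1,6-dien-4-yl peroxide
Product: 16 3-[(tert-butyldimethylsilyl)peroxy]-3-methylpentanedioic acid
Conditions: RuCl3 (5 mol %), NaIO4 (9 equiv), EtOAc/MeCN/H2O, 0 → 23 °C
Reagents that add atoms: sodium periodate, [Na+].[O-]I(=O)(=O)=O; water, O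
Why: RuO4-catalysed oxidative cleavage turns each terminal vinyl group into a carboxylic acid with loss of one carbon, and the peroxide is already at its highest oxidation level.

Step 12
Reactants: 16 3-[(tert-butyldimethylsilyl)peroxy]-3-methylpentanedioic acid
Product: 17 4-[(tert-butyldimethylsilyl)peroxy]-4-methyloxane-2,6-dione (achiral cyclic anhydride)
Conditions: DCC (1.0 equiv), CH2Cl2, 0 → 23 °C
Reagents that add atoms: none
Why: Carbodiimide cyclodehydration of a 3,3-disubstituted glutaric acid is helped by the geminal disubstituent effect and runs at room temperature, which spares the peroxide.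

Step 13
Reactants: 12 [(1E,5E,9R)-10-iodo-9-methyldeca-1,5-dien-1-yl]benzene; 17 4-[(tert-butyldimethylsilyl)peroxy]-4-methyloxane-2,6-dione
Product: 19 (3R,7R,10E,14E)-3-[(tert-butyldimethylsilyl)peroxy]-3,7-dimethyl-5-oxo-15-phenylpentadeca-10,14-dienoic acid, via alkylzinc iodide 18 (not isolated)
Conditions: 12, Zn dust (activated), LiCl, THF, 25–40 °C; then 17, [Rh(cod)Cl]2 (5 mol %), (S)-t-Bu-PHOX (10 mol %), THF, 23 → 40 °C; cold 0.5 M HCl
Reagents that add atoms: none
Why: Proposed new method: monovalent rhodium carrying the chiral phosphinooxazoline should insert into one of the two enantiotopic acyl C–O bonds of 17, the resulting acyl rhodium carboxylate takes up the alkyl group of 18 by transmetalation, and reductive elimination forms C5–C1' and releases 19 as its zinc carboxylate. The closest known reaction type is the rhodium/phosphinooxazoline-catalysed enantioselective alkylative desymmetrisation of meso-dimethylglutaric anhydrides with alkylzinc halides; an anhydride whose only prostereogenic atom is a remote, peroxide-bearing ring carbon has not been shown. No ring is closed; the temporary oxane-2,6-dione ring is opened. C3 is the only new stereocentre and is set by the catalyst, which reads the difference between the small methyl group and the bulky silylperoxy group on the ring carbon between the two carbonyl arms, while C2' comes unchanged from 12. The step needs enantiotopic-group selectivity, a single addition (ketone and carboxylate of 19 are inert to alkylzinc iodides), reductive elimination ahead of beta-hydride elimination or decarbonylation, and survival of the O–O bond, which is shielded by the tertiary carbon on one side and the TBS group on the other.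

Step 14
Reactants: 19 (3R,7R,10E,14E)-3-[(tert-butyldimethylsilyl)peroxy]-3,7-dimethyl-5-oxo-15-phenylpentadeca-10,14-dienoic acid
Product: 21 (1S,5R)-5-methyl-1-[(2R,5E,9E)-2-methyl-10-phenyldeca-5,9-dien-1-yl]-2,6,7-trioxabicyclo[3.2.1]octan-3-one, via peroxy lactol 20 (not isolated)
Conditions: HF·pyridine, THF, 0 °C; aqueous work-up; then DCC, CH2Cl2, 0 → 23 °C
Reagents that add atoms: none
Why: Fluoride frees the hydroperoxide, which adds to the C5 ketone (5-exo-trig peroxyhemiketalisation), and because the two lactol epimers interconvert through the open form while only the one with OH cis to the CH2CO2H arm can reach the activated acid, carbodiimide lactonisation should funnel all material into one bridged lactone whose C5 configuration is dictated by C3.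

Step 15
Reactants: 21 (1S,5R)-5-methyl-1-[(2R,5E,9E)-2-methyl-10-phenyldeca-5,9-dien-1-yl]-2,6,7-trioxabicyclo[3.2.1]octan-3-one
Product: 22 2-[(3R,5R)-3,5-dimethyl-5-[(2R,5E,9E)-2-methyl-10-phenyldeca-5,9-dien-1-yl]-1,2-dioxolan-3-yl]acetic acid
Conditions: TiCl4 (1 equiv), then MeTiCl3 (3 equiv, from Me2Zn and TiCl4 in CH2Cl2), CH2Cl2, −78 → −40 °C; 1 M HCl
Reagents that add atoms: dimethylzinc, C[Zn]C (methyl source, transmetalated in the flask to methyltitanium trichloride, C[Ti](Cl)(Cl)Cl)
Why: Proposed new method: the titanium Lewis acid should ionise the acyloxy peroxyketal bond (C1–O2 of the bicycle) to a peroxycarbenium ion whose one face stays covered by the tethered titanium carboxylate, so that MeTiCl3, a non-basic donor without beta hydrogen, delivers methyl to the open face, places CH3 trans to the acid arm (5R, both methyl groups cis) and frees the acid; the closest known reaction types are the Lewis acid-mediated substitution of 3-alkoxy-1,2-dioxolanes by silyl nucleophiles through peroxycarbenium ions and the invertive opening of acetals by MeTiCl3.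

Compound list
1 | 1-phenylprop-2-en-1-ol (racemic) | C=CC(O)c1ccccc1 | starting material
2 | [1-(ethenyloxy)prop-2-en-1-yl]benzene | C=COC(C=C)c1ccccc1 | intermediate
3 | (E)-5-phenylpent-4-enal | O=CCC/C=C/c1ccccc1 | intermediate
4 | [(1E,5E)-6-iodohexa-1,5-dien-1-yl]benzene | I/C=C/CC/C=C/c1ccccc1 | intermediate
5 | methyl (S)-3-hydroxy-2-methylpropanoate | C[C@H](C(=O)OC)CO | starting material
6 | methyl (S)-3-[(tert-butyldimethylsilyl)oxy]-2-methylpropanoate | C[C@H](C(=O)OC)CO[Si](C)(C)C(C)(C)C | intermediate
7 | (S)-3-[(tert-butyldimethylsilyl)oxy]-2-methylpropanal | C[C@H](C=O)CO[Si](C)(C)C(C)(C)C | intermediate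
8 | (R)-tert-butyldimethyl[(2-methylbut-3-en-1-yl)oxy]silane | C[C@H](C=C)CO[Si](C)(C)C(C)(C)C | intermediate
9 | 9-[(R)-4-[(tert-butyldimethylsilyl)oxy]-3-methylbutyl]-9-borabicyclo[3.3.1]nonane | C[C@H](CCB1C2CCCC1CCC2)CO[Si](C)(C)C(C)(C)C | intermediate
10 | tert-butyldimethyl{[(2R,5E,9E)-2-methyl-10-phenyldeca-5,9-dien-1-yl]oxy}silane | C[C@H](CC/C=C/CC/C=C/c1ccccc1)CO[Si](C)(C)C(C)(C)C | intermediate
11 | (2R,5E,9E)-2-methyl-10-phenyldeca-5,9-dien-1-ol | C[C@H](CC/C=C/CC/C=C/c1ccccc1)CO | intermediate
12 | [(1E,5E,9R)-10-iodo-9-methyldeca-1,5-dien-1-yl]benzene | C[C@H](CC/C=C/CC/C=C/c1ccccc1)CI | intermediate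
13 | 4-methylhepta-1,6-dien-4-ol | C=CCC(C)(O)CC=C | starting material
14 | 4-hydroperoxy-4-methylhepta-1,6-diene | C=CCC(C)(OO)CC=C | intermediate
15 | tert-butyldimethylsilyl 4-methylhepta-1,6-dien-4-yl peroxide | C=CCC(C)(CC=C)OO[Si](C)(C)C(C)(C)C | intermediate
16 | 3-[(tert-butyldimethylsilyl)peroxy]-3-methylpentanedioic acid | CC(CC(=O)O)(CC(=O)O)OO[Si](C)(C)C(C)(C)C | intermediate
17 | 4-[(tert-butyldimethylsilyl)peroxy]-4-methyloxane-2,6-dione | CC1(OO[Si](C)(C)C(C)(C)C)CC(=O)OC(=O)C1 | intermediate
18 | [(2R,5E,9E)-2-methyl-10-phenyldeca-5,9-dien-1-yl]zinc iodide | C[C@H](CC/C=C/CC/C=C/c1ccccc1)C[Zn]I | intermediate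
19 | (3R,7R,10E,14E)-3-[(tert-butyldimethylsilyl)peroxy]-3,7-dimethyl-5-oxo-15-phenylpentadeca-10,14-dienoic acid | C[C@H](CC/C=C/CC/C=C/c1ccccc1)CC(=O)C[C@](C)(CC(=O)O)OO[Si](C)(C)C(C)(C)C | intermediate
20 | 2-[(3R)-5-hydroxy-3-methyl-5-[(2R,5E,9E)-2-methyl-10-phenyldeca-5,9-dien-1-yl]-1,2-dioxolan-3-yl]acetic acid (both C5 epimers, equilibrating) | C[C@H](CC/C=C/CC/C=C/c1ccccc1)CC1(O)C[C@](C)(CC(=O)O)OO1 | intermediate
21 | (1S,5R)-5-methyl-1-[(2R,5E,9E)-2-methyl-10-phenyldeca-5,9-dien-1-yl]-2,6,7-trioxabicyclo[3.2.1]octan-3-one | C[C@H](CC/C=C/CC/C=C/c1ccccc1)C[C@]12C[C@](C)(CC(=O)O1)OO2 | intermediate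
22 | 2-[(3R,5R)-3,5-dimethyl-5-[(2R,5E,9E)-2-methyl-10-phenyldeca-5,9-dien-1-yl]-1,2-dioxolan-3-yl]acetic acid | C[C@H](CC/C=C/CC/C=C/c1ccccc1)C[C@]1(C)C[C@](C)(CC(=O)O)OO1 | target

Total steps: 15. Longest linear sequence: 9 (steps 3–8, then 13–15).

Steps most likely to fail

Step 13 (key step). The catalyst may discriminate poorly between the two enantiotopic carbonyl groups. The low-valent metal or its phosphine may reduce the O–O bond. Radical cyclisation onto the C5'–C6' alkene may occur during zinc insertion. The fallback uses known chemistry, sets out from 17 and comes back at 19. Desymmetrising thiolysis of 17 with cyclohexanethiol under a cinchona-derived bifunctional sulfonamide organocatalyst (MTBE, 23 °C) should give the S-cyclohexyl hemithioester F1. Its free acid is masked in the flask as the trimethylsilyl ester F2 (Me3SiCl, Et3N). Fukuyama coupling of F2 with 18 (PdCl2(PPh3)2, THF/toluene, 23 °C) and acidic work-up should then give 19.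

Step 15. The peroxycarbenium ion may be captured by the C5'–C6' alkene. The methyl donor may attack the O–O bond. Facial control may be lost if methyl is delivered from the titanium carboxylate itself. The fallback uses known chemistry, sets out from 19 and comes back at 22. MeTi(OiPr)3 (THF, 0 → 23 °C) should add to the ketone to give the tertiary alcohol F3 as both C5 epimers. HF·pyridine frees the hydroperoxy alcohol F4. Catalytic TsOH in CH2Cl2 closes the dioxolane by acid-catalysed alkylation of the hydroperoxide by the tertiary alcohol. This path gives up stereocontrol at C5, so 22 is separated by HPLC from the C5 epimer F5.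

Step 14. The open beta-hydroperoxy ketone may lose hydroperoxide by elimination. The hindered lactol OH may also fail to reach the activated acid, in which case the acid ends as an N-acylurea. The fallback sets out from 19 and comes back at 21. It closes the lactone ring first: (CF3CO)2O and 2,6-lutidine (CH2Cl2, 0 °C) should convert the delta-keto acid into the enol lactone F6. HF·pyridine then removes the silyl group and catalyses Markovnikov addition of the hydroperoxide across the enol ester double bond. For geometric reasons this addition can only give the bridged lactone 21.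

Further compounds
F1 | step 13 | 3-[(tert-butyldimethylsilyl)peroxy]-5-(cyclohexylsulfanyl)-3-methyl-5-oxopentanoic acid (C3 arranged as in 19) | O=C(SC1CCCCC1)C[C@](C)(CC(=O)O)OO[Si](C)(C)C(C)(C)C
F2 | step 13 | trimethylsilyl ester of F1 | O=C(SC1CCCCC1)C[C@](C)(CC(=O)O[Si](C)(C)C)OO[Si](C)(C)C(C)(C)C
F3 | step 15 | (3R,7R,10E,14E)-3-[(tert-butyldimethylsilyl)peroxy]-5-hydroxy-3,5,7-trimethyl-15-phenylpentadeca-10,14-dienoic acid (both C5 epimers) | C[C@H](CC/C=C/CC/C=C/c1ccccc1)CC(C)(O)C[C@](C)(CC(=O)O)OO[Si](C)(C)C(C)(C)C
F4 | step 15 | (3R,7R,10E,14E)-3-hydroperoxy-5-hydroxy-3,5,7-trimethyl-15-phenylpentadeca-10,14-dienoic acid (both C5 epimers) | C[C@H](CC/C=C/CC/C=C/c1ccccc1)CC(C)(O)C[C@](C)(CC(=O)O)OO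
F5 | step 15 | 2-[(3R,5S)-3,5-dimethyl-5-[(2R,5E,9E)-2-methyl-10-phenyldeca-5,9-dien-1-yl]-1,2-dioxolan-3-yl]acetic acid (C5 epimer of 22) | C[C@H](CC/C=C/CC/C=C/c1ccccc1)C[C@@]1(C)C[C@](C)(CC(=O)O)OO1
F6 | step 14 | 4-[(tert-butyldimethylsilyl)peroxy]-4-methyl-6-[(2R,5E,9E)-2-methyl-10-phenyldeca-5,9-dien-1-yl]-3,4-dihydro-2H-pyran-2-one (C4 arranged as C3 in 19) | C[C@H](CC/C=C/CC/C=C/c1ccccc1)CC1=C[C@@](C)(OO[Si](C)(C)C(C)(C)C)CC(=O)O1
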